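## Retrosynthetic overview

- Kazinol J (16) comes from its tris-MOM ether 15 by one global acetal cleavage. Both benzene rings are purchased, so no ring is formed at any stage.
- 15 comes from aryl iodide 13, 3-arylpropyl bromide 5 and prenylBpin 14 in one Pd/norbornene (Catellani) three-component coupling. This step makes the ring-B C1–CH2 bond, which unites the two halves, and the ring-B C2–prenyl bond in the same operation.
- Enabling feature: the catechol ring (ring B) carries the propyl chain at C1, prenyl at C2, prenyl at C3, OH at C4, OH at C5 and H at C6. Its three carbon substituents therefore sit on contiguous carbons C1–C2–C3 beside the unsubstituted C6. An iodine on C2 has the C3 prenyl as its blocking ortho group and C1–H as its only ortho C–H, and C1 is flanked on its outer side only by C6–H.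
- 13 comes from 4-bromocatechol 6 by MOM protection, deprotonation between Br and OMOM with prenylation, and Br-to-I exchange. 5 comes from 4-bromo-3-methoxyphenol 1 by MOM protection and Cu-catalysed Grignard alkylation with 1,3-dibromopropane.

Key step: step 6

Remark: 16 has no stereocentre and both alkenes end in CMe2, so the SMILES describes one achiral compound and no enantiomer or E/Z isomer has to be controlled.
Remark: the catalyst-bound organopalladium species of step 6 are turnover states of the catalyst. They are described in its Why line and carry no compound number.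

## Route

Step 1
Reactants: 1 4-bromo-3-methoxyphenol
Product: 2 1-bromo-2-methoxy-4-(methoxymethoxy)benzene
Conditions: MOMCl (1.3 equiv), i-Pr2NEt (1.6 equiv), CH2Cl2, 0 °C to rt
Reagents that add atoms: chloromethyl methyl ether (MOMCl), COCCl
Why: Williamson-type O-alkylation of the only phenol gives a MOM acetal that tolerates Mg, Cu, Pd and carbonate and can be removed later without hydrogenation.

Step 2
Reactants: 2 1-bromo-2-methoxy-4-(methoxymethoxy)benzene; 3 1,3-dibromopropane
Product: 5 1-(3-bromopropyl)-2-methoxy-4-(methoxymethoxy)benzene, via arylmagnesium bromide 4 (not isolated)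
Conditions: Mg (I2-activated), THF, 50 °C; then added slowly to 3 (4 equiv), Li2CuCl4 (3 mol %), THF, 0 °C to rt
Reagents that add atoms: none
Why: Copper-catalysed Grignard–alkyl halide cross-coupling (Kochi-type) is used, and inverse addition into excess dibromide should limit substitution to one C–Br bond.

Step 3
Reactants: 6 4-bromobenzene-1,2-diol (4-bromocatechol)
Product: 7 4-bromo-1,2-bis(methoxymethoxy)benzene
Conditions: MOMCl (2.6 equiv), i-Pr2NEt (3.2 equiv), CH2Cl2, 0 °C to rt, argon
Reagents that add atoms: chloromethyl methyl ether (MOMCl), COCCl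
Why: Double Williamson-type O-alkylation masks the oxidation-prone catechol and installs the ortho-directing OMOM group needed in step 4.

Step 4
Reactants: 7 4-bromo-1,2-bis(methoxymethoxy)benzene; 8 prenyl bromide (1-bromo-3-methylbut-2-ene)
Product: 11 1-bromo-3,4-bis(methoxymethoxy)-2-(3-methylbut-2-en-1-yl)benzene, via aryllithium 9 (not isolated), via arylcopper 10 (not isolated)
Conditions: 7 added to LDA (commercial solution, 1.15 equiv), THF, −78 °C; CuBr·SMe2 (1.15 equiv), −78 °C; 8 (1.5 equiv), −78 to 0 °C
Reagents that add atoms: none
Why: Directed ortho-metalation with an amide base (no Br/Li exchange) removes the most acidic proton, the one flanked by Br and OMOM; Li-to-Cu transmetalation suppresses LiBr loss, and the arylcopper substitutes prenyl bromide at its primary carbon (SN2 allylation).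

Step 5
Reactants: 11 1-bromo-3,4-bis(methoxymethoxy)-2-(3-methylbut-2-en-1-yl)benzene
Product: 13 1-iodo-3,4-bis(methoxymethoxy)-2-(3-methylbut-2-en-1-yl)benzene, via aryllithium 12 (not isolated)
Conditions: n-BuLi (1.05 equiv), THF, −78 °C; I2 (1.1 equiv), THF, −78 °C; aq. Na2S2O3 quench
Reagents that add atoms: iodine, II
Why: Bromine–lithium exchange followed by iodinolysis is faster at −78 °C than any ortho- or allylic deprotonation and faster than iodine addition to the alkene, and it supplies the C–I bond that the Pd/norbornene relay needs for rapid oxidative addition.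

Step 6
Reactants: 13 1-iodo-3,4-bis(methoxymethoxy)-2-(3-methylbut-2-en-1-yl)benzene; 5 1-(3-bromopropyl)-2-methoxy-4-(methoxymethoxy)benzene; 14 prenylBpin (4,4,5,5-tetramethyl-2-(3-methylbut-2-en-1-yl)-1,3,2-dioxaborolane)
Product: 15 1-{3-[2-methoxy-4-(methoxymethoxy)phenyl]propyl}-4,5-bis(methoxymethoxy)-2,3-bis(3-methylbut-2-en-1-yl)benzene
Conditions: Pd(OAc)2 (10 mol %), P(2-furyl)3 (22 mol %), norbornene (2 equiv), Cs2CO3 (4 equiv), 5 (1.5 equiv), 14 (2 equiv, slow addition), MeCN–H2O (50:1), 85 °C, argon
Reagents that add atoms: none
Why: Proposed new method: Pd(0) inserts into the C–I bond of 13, norbornene carbopalladates, and carbonate-assisted palladation of the single free ortho C–H gives an aryl–norbornyl palladacycle that adds the primary C–Br bond of 5 to reach Pd(IV) and reductively eliminates the new aryl–CH2 bond. The norbornyl-bearing carbon is then flanked by two ortho substituents, so β-carbon elimination expels norbornene and leaves aryl–Pd(II)–Br on the former C–I carbon, where base-assisted transmetalation with 14 and reductive elimination place the second prenyl group. The closest known reaction type is the Catellani ortho-alkylation/ipso-Suzuki–Miyaura three-component coupling with arylboronic acids, and linear-selective Suzuki–Miyaura prenylation of aryl halides with 14 is known separately; only an allylic boronate as the terminator of the relay is untested. No ring is closed and no stereocentre is formed. Site selectivity comes from the substrate: the prenyl group next to iodine blocks one ortho position and supplies the strain for norbornene extrusion, the reacting C–H has only C–H as its outer neighbour, and the two ortho groups around Pd in the last intermediate disfavour C–C formation at the tertiary allyl terminus, so the linear prenyl isomer is expected. Order selectivity (relay before termination) rests on fast norbornene insertion, excess norbornene and slow addition of 14, and the trisubstituted prenyl alkenes are too hindered to act as Heck acceptors.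

Step 7
Reactants: 15 1-{3-[2-methoxy-4-(methoxymethoxy)phenyl]propyl}-4,5-bis(methoxymethoxy)-2,3-bis(3-methylbut-2-en-1-yl)benzene
Product: 16 Kazinol J
Conditions: HCl (commercial 1.25 M solution in MeOH, substoichiometric), MeOH, rt to 40 °C, argon; NaHCO3 quench
Reagents that add atoms: none
Why: Acid-catalysed transacetalisation of the three aryl MOM ethers with methanol frees all phenols at once, and dilute acid with mild temperature should keep the ortho-prenylphenol from cyclising while argon protects the catechol.

## Compound list

1 | 4-bromo-3-methoxyphenol | COc1cc(O)ccc1Br | starting material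
2 | 1-bromo-2-methoxy-4-(methoxymethoxy)benzene | COCOc1ccc(Br)c(OC)c1 | intermediate
3 | 1,3-dibromopropane | BrCCCBr | starting material
4 | [2-methoxy-4-(methoxymethoxy)phenyl]magnesium bromide | COCOc1ccc([Mg]Br)c(OC)c1 | intermediate
5 | 1-(3-bromopropyl)-2-methoxy-4-(methoxymethoxy)benzene | COCOc1ccc(CCCBr)c(OC)c1 | intermediate
6 | 4-bromobenzene-1,2-diol | Oc1ccc(Br)cc1O | starting material
7 | 4-bromo-1,2-bis(methoxymethoxy)benzene | COCOc1ccc(Br)cc1OCOC | intermediate
8 | prenyl bromide (1-bromo-3-methylbut-2-ene) | CC(C)=CCBr | starting material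
9 | [6-bromo-2,3-bis(methoxymethoxy)phenyl]lithium | COCOc1ccc(Br)c([Li])c1OCOC | intermediate
10 | [6-bromo-2,3-bis(methoxymethoxy)phenyl]copper | COCOc1ccc(Br)c([Cu])c1OCOC | intermediate
11 | 1-bromo-3,4-bis(methoxymethoxy)-2-(3-methylbut-2-en-1-yl)benzene | COCOc1ccc(Br)c(CC=C(C)C)c1OCOC | intermediate
12 | [3,4-bis(methoxymethoxy)-2-(3-methylbut-2-en-1-yl)phenyl]lithium | COCOc1ccc([Li])c(CC=C(C)C)c1OCOC | intermediate
13 | 1-iodo-3,4-bis(methoxymethoxy)-2-(3-methylbut-2-en-1-yl)benzene | COCOc1ccc(I)c(CC=C(C)C)c1OCOC | intermediate
14 | 4,4,5,5-tetramethyl-2-(3-methylbut-2-en-1-yl)-1,3,2-dioxaborolane (prenylBpin) | CC(C)=CCB1OC(C)(C)C(C)(C)O1 | starting material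
15 | 1-{3-[2-methoxy-4-(methoxymethoxy)phenyl]propyl}-4,5-bis(methoxymethoxy)-2,3-bis(3-methylbut-2-en-1-yl)benzene | COCOc1ccc(CCCc2cc(OCOC)c(OCOC)c(CC=C(C)C)c2CC=C(C)C)c(OC)c1 | intermediate
16 | Kazinol J, 5-[3-(4-hydroxy-2-methoxyphenyl)propyl]-3,4-bis(3-methylbut-2-en-1-yl)benzene-1,2-diol | COc1cc(O)ccc1CCCc1cc(O)c(O)c(CC=C(C)C)c1CC=C(C)C | target

## Step count and risks

Total step count: 7.
Longest linear sequence: 5 steps (steps 3, 4, 5, 6 and 7, starting from 4-bromocatechol 6).

**Risk 1: step 6 (bears the label "Proposed new method:").**
- Prenyl transfer from boron to the first aryl–Pd–I species could occur before the norbornene relay, so that no fragment union takes place.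
- Hydride termination could follow β-hydride loss from the tertiary σ-allyl isomer.
- Prenyl transfer could occur through the branched terminus.
- The last aryl–Pd species could undergo intramolecular C–H arylation of the anisole ring.

The fallback uses only known chemistry, a sterically differentiated sequential cross-coupling of an ortho-dibromide. It sets out from 7 and from 4 (made from 2 as in step 2) and returns at 15.
- Bromination of 7 with NBS in MeCN (0 °C to rt), done before any alkene is present, should give 1,2-dibromo-4,5-bis(methoxymethoxy)benzene F1.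
- LDA in THF at −78 °C should give [2,3-dibromo-5,6-bis(methoxymethoxy)phenyl]lithium F2.
- CuBr·SMe2 should then give [2,3-dibromo-5,6-bis(methoxymethoxy)phenyl]copper F3.
- Reaction of F3 with 8 should give 1,2-dibromo-4,5-bis(methoxymethoxy)-3-(3-methylbut-2-en-1-yl)benzene F4.
- In parallel, 4 with allyl bromide should give 2-methoxy-4-(methoxymethoxy)-1-(prop-2-en-1-yl)benzene F5.
- 9-BBN-H should add to the terminal alkene of F5 to give 9-{3-[2-methoxy-4-(methoxymethoxy)phenyl]propyl}-9-borabicyclo[3.3.1]nonane F6.
- B-alkyl Suzuki–Miyaura coupling of F6 with F4 [PdCl2(dppf), K3PO4, THF–DMF–H2O, 50 °C] should take place at the bromide whose outer neighbour is only C–H. It forms the same aryl–CH2 bond and gives 2-bromo-1-{3-[2-methoxy-4-(methoxymethoxy)phenyl]propyl}-4,5-bis(methoxymethoxy)-3-(3-methylbut-2-en-1-yl)benzene F7.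
- Linear-selective Suzuki–Miyaura prenylation of F7 with 14 (bulky NHC–Pd or dialkylbiarylphosphine–Pd catalyst, aq. KOH, THF, 70 °C) returns to 15.

**Risk 2: step 4.**
- LiBr could be lost from the ortho-bromoaryl metal (aryne formation) during the comparatively slow transmetalation and allylation.
- Prenyl bromide could be attacked at its tertiary end.

The fallback sets out from 7 and returns at 11. It replaces the nucleophilic allylation by a cross-coupling of a stable dihalide.
- Aryllithium 9 is generated as in step 4 and quenched at once at −78 °C with iodine to give 1-bromo-2-iodo-3,4-bis(methoxymethoxy)benzene F8.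
- Chemoselective, linear-selective Suzuki–Miyaura prenylation of the C–I bond of F8 with 14 (1.0 equiv, Pd/dialkylbiarylphosphine, aq. K3PO4, THF, 40 °C) should give 11 with the C–Br bond retained.

**Risk 3: step 7.**
- The freed ring-B C4 phenol could add to the neighbouring prenyl alkene under acid catalysis (chroman formation).
- The liberated catechol could be oxidised by air.

The fallback sets out from 15 and returns at 16. It avoids Brønsted acid by a silyl-transfer deprotection.
- TMSOTf with 2,2'-bipyridyl in MeCN (0 °C to rt) should convert the three aryl MOM ethers into 1-{3-[2-methoxy-4-(trimethylsilyloxy)phenyl]propyl}-2,3-bis(3-methylbut-2-en-1-yl)-4,5-bis(trimethylsilyloxy)benzene F9.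
- Addition of water under the buffered conditions should hydrolyse F9 to 16.

## Further compounds

F1 | step 6 | 1,2-dibromo-4,5-bis(methoxymethoxy)benzene | COCOc1cc(Br)c(Br)cc1OCOC
F2 | step 6 | [2,3-dibromo-5,6-bis(methoxymethoxy)phenyl]lithium | COCOc1cc(Br)c(Br)c([Li])c1OCOC
F3 | step 6 | [2,3-dibromo-5,6-bis(methoxymethoxy)phenyl]copper | COCOc1cc(Br)c(Br)c([Cu])c1OCOC
F4 | step 6 | 1,2-dibromo-4,5-bis(methoxymethoxy)-3-(3-methylbut-2-en-1-yl)benzene | COCOc1cc(Br)c(Br)c(CC=C(C)C)c1OCOC
F5 | step 6 | 2-methoxy-4-(methoxymethoxy)-1-(prop-2-en-1-yl)benzene | COCOc1ccc(CC=C)c(OC)c1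
F6 | step 6 | 9-{3-[2-methoxy-4-(methoxymethoxy)phenyl]propyl}-9-borabicyclo[3.3.1]nonane | COCOc1ccc(CCCB2C3CCCC2CCC3)c(OC)c1
F7 | step 6 | 2-bromo-1-{3-[2-methoxy-4-(methoxymethoxy)phenyl]propyl}-4,5-bis(methoxymethoxy)-3-(3-methylbut-2-en-1-yl)benzene | COCOc1ccc(CCCc2cc(OCOC)c(OCOC)c(CC=C(C)C)c2Br)c(OC)c1
F8 | step 4 | 1-bromo-2-iodo-3,4-bis(methoxymethoxy)benzene | COCOc1ccc(Br)c(I)c1OCOC
F9 | step 7 | 1-{3-[2-methoxy-4-(trimethylsilyloxy)phenyl]propyl}-2,3-bis(3-methylbut-2-en-1-yl)-4,5-bis(trimethylsilyloxy)benzene | COc1cc(O[Si](C)(C)C)ccc1CCCc1cc(O[Si](C)(C)C)c(O[Si](C)(C)C)c(CC=C(C)C)c1CC=C(C)C
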